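The earlier runs and the new flask were computed for an exercise; scatter was added.

Thursday's run and Monday's run differ in c(free catalyst), and I read them by counting turnovers of the single-handed free catalyst, which makes left-handed product from the racemate while gas enters a solution that starts without it.

all flasks: left-handed substrate 0.32 M; right-handed substrate 0.32 M; gas 33 mM (held)

|  | free catalyst | remark | time |
|---|---|---|---|
| Thursday's | 0.15 mM | run made earlier |  |
| Monday's | 1.8 mM | run made earlier |  |
| blue | 0.50 mM |  | 10 min |
| teal | 0.25 mM |  | 10 min |
| amber | 0.74 mM |  | 10 min |
| green | 3.0 mM |  | 10 min |
| violet | 2.0 mM |  | 10 min |

- Thursday's (time / min: left-handed product / %): 1.50: 1.6; 3.00: 3.1; 5.00: 3.3; 6.00: 3.9; 8.00: 5.5; 10.0: 7.2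
- Monday's (time / min: left-handed product / %): 0.833: 2.2; 1.33: 4.5; 2.00: 8.3; 4.00: 17.7; 6.00: 26.8; 10.0: 39.2

(scatter of a reading: 1 percentage point)

- the flasks put in order of amount of left-handed product, in percent of the left-handed substrate and right-handed substrate together charged, best first, at 10 min (blue / teal / amber / green / violet)
- the amount of left-handed product, in percent of the left-handed substrate and right-handed substrate together charged of the flask you put first, at 10 min
- the amount of left-handed product, in percent of the left-handed substrate and right-handed substrate together charged of the flask you put last, at 10 min

- free catalyst is single-handed; left-handed substrate and right-handed substrate are mirror images of each other, charged as a racemate, each of them at the stated concentration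
- the numbers in the tables scatter with a standard deviation of 1 percentage point
- at the start none of the gas is in solution

I begin with the last row of each table. Thursday's run stands at 7.2% left-handed product after 10.0 min, which is a turnover number of 307 per free catalyst charged. Monday's run stands at 39.2%, which is 139, so each catalyst in Monday's run has done fewer turnovers, although the flask holds more product.

I hold each count against a limit. Left-handed product comes from left-handed substrate, the limiting reagent, whose charge is half of the substrates together. Green therefore has 107 as its turnover ceiling, c(left-handed substrate)/c(free catalyst) as charged. The same ratio gives Thursday's run 2130 and Monday's run 178, so Thursday's run has used 14.4% of its ceiling and Monday's run 78.1%.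

Green's ceiling lies below Monday's count, so green cannot repeat that count, and I place it above Monday's reading but under half of the substrates. Teal's catalyst lies between the two runs, and if its count lies between theirs as well, my own reckoning puts teal between 5.44% and 12.0%. I expect product to rise with catalyst, green first and teal last.

The forecast gives green > violet > amber > blue > teal, with green at 45% (41% to 49%) and teal at 10.5% (9% to 12.5%), a range for teal narrower than my bracket, and it stands on its own grounds: “Both facts point to gas transfer limiting the rate, since the flask starts with no dissolved gas.”

The flasks give green > violet > amber > blue > teal, with green at 45.1% and teal at 9.82%.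

    partner + catalyst intermediate B → free catalyst + right-handed product (k = 0.861 M⁻¹ s⁻¹)
    free catalyst + right-handed substrate ⇌ catalyst intermediate B (K = 3.17 M⁻¹, k = 62.3 M⁻¹ s⁻¹)
    gas ⇌ partner, rate k3*(csat - [partner]) (kL = 0.0385 s⁻¹)
    free catalyst + left-handed substrate ⇌ catalyst intermediate A (K = 5.47 M⁻¹, k = 116 M⁻¹ s⁻¹)
    partner + free catalyst → spent catalyst (k = 0.0287 M⁻¹ s⁻¹)
    partner + catalyst intermediate A → free catalyst + left-handed product (k = 36.4 M⁻¹ s⁻¹)

Green's 45.1% is 96.2 turnovers per free catalyst charged against the ceiling of 107, which is 90.2% of it at 10.0 min. Green read at 15 min holds 49.4% left-handed product, which is 105 turnovers, or 98.8% of the same ceiling, and in that flask unbound left-handed substrate is down to 1.3% of its charge, while 94% of the right-handed substrate remains unbound.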